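# Isolicoflavonol: a six-step route through a thermal phloroglucinol/β-keto ester condensation

## Analysis of the target

Isolicoflavonol (14) is a flavonol: a 4H-chromen-4-one (ring A fused to the pyranone ring C) with hydroxyls at C3, C5 and C7, and at C2 a 4-hydroxyphenyl ring B that carries a 3-methylbut-2-enyl (prenyl) chain at C3'. It has no stereocentre and no stereogenic double bond, so the problem is one of connectivity and chemoselectivity only. The most sensitive group is the trisubstituted prenyl alkene, which is attacked by peracids, dioxiranes and strong acid, and to which the neighbouring 4'-hydroxyl adds under acid to give a 2,2-dimethylchroman. The 3-hydroxy-4-pyranone enol and the polyphenol are oxidised by air once ionised, and the four hydroxyls differ in acidity and must be told apart. The difficulty is that the usual ways to the C3 hydroxyl oxidise a finished flavone or chalcone and so compete for the prenyl alkene, and that ring B needs exactly one prenyl group ortho to its hydroxyl. The strategy rests on ring A: C5, C7 and C8a bear oxygen, so ring A (C4a, C5 to C8, C8a) is a phloroglucinol nucleus with threefold symmetry. Any of its carbons can become C4a and any neighbouring hydroxyl can become O1, so ring C can be closed onto unprotected phloroglucinol (10) by a C2–C3–C4 unit that already carries ring B on C2 and the oxygen on C3.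

## Retrosynthetic reasoning

**14 to 12.** The last bonds cut are the ester C–O bond at O3 and the acetal C–O bond at O4', which leads from 14 through 13 to 12. A benzoate on the enol oxygen leaves under mild basic alcoholysis and a methoxymethyl acetal under dilute acid. An alkyl ether at O3 would need Lewis acids that also attack the prenyl group. The forward step must remove both groups in one flask, keep air away while the flavonol is an anion, and use acid mild enough that the freed 4'-hydroxyl does not add to the alkene.

**12 to 9 and 10.** Ring C is opened at C4–C4a and O1–C2. These cuts release ring A as 10, which is symmetric, needs no protection and raises no regiochemical question. The partner 9 then holds C2 with ring B, C3 with its oxygen and C4 as an ester carbon. Cuts at C2–C1' or inside ring A would leave the pyranone and the C3 oxygen still to be made. The gain is one ring, two skeletal bonds and the full oxidation pattern in one operation. The forward reaction must acylate a ring carbon of 10 with the ester carbon of 9 (giving the open diketone 11) and close a flanking hydroxyl onto the aryl ketone, in the chromone sense and not the coumarin sense.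

**9 to 7 and 8.** The C–O bond at the future C3 is cut so that the oxygen arrives as an electrophile from peroxide 8 on the stabilised enolate of 7. This places the oxygenation at an acyclic stage with no free phenol, and it removes any later oxidation of a heterocycle. The prenyl alkene is already present here and does meet this one oxidant. A diacyl peroxide reacts with enolates at 0 °C and not with isolated alkenes, and it is the only oxidant on the route.

**7 to 5 and 6.** The bond between the α-carbon and the ester carbon is cut, which is a crossed Claisen condensation in the forward sense. Carbonate 6 cannot enolise, so only the methyl ketone of 5 can act as the nucleophile.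

**5 to 3 and 4.** The aryl–CH2 bond at C3' is cut. The iodine of 3 fixes the position of the chain, whereas C-alkylation of a phenoxide would give mixtures of O-alkylated, C-alkylated and dialkylated products. The forward coupling with stannane 4 must form the bond at the CH2 end of the allyl unit.

**3 to 1 and 2.** The O–CH2 bond of the acetal is cut. The phenol of 1 is masked first, so that it does not consume base in the Claisen step, does not react with 8, and is not free next to the prenyl chain in the melt of step 5.

## Alternatives that were turned down

Alternative 1: Ring C is cut at O1–C8a, C4–C4a and O1–C2, which gives an aryne and an arylpropiolic acid.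
- Forward key step: fluoride acts on 3,5-bis(methoxymethoxy)-2-(trimethylsilyl)phenyl trifluoromethanesulfonate A3 to release the aryne. The carboxylate of 3-[4-(methoxymethoxy)-3-(3-methylbut-2-en-1-yl)phenyl]prop-2-ynoic acid A2 adds at the aryne carbon remote from the flanking alkoxy group. The aryl anion attacks the acyl carbon and the four-membered intermediate opens, which amounts to insertion into the C–O bond of the acid. 6-endo addition of the new phenol to the ynone then gives 5,7-bis(methoxymethoxy)-2-[4-(methoxymethoxy)-3-(3-methylbut-2-en-1-yl)phenyl]-4H-chromen-4-one A1 as the product of the key step.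
- For: the step runs near room temperature under neutral fluoride, so the acetals and the alkene are safe. Aryne polarisation sets the ring A regiochemistry. On mildness it is stronger than a melt at 240 °C.
- Against: A1 is a flavone with hydrogen at C3, so the C3 oxygen must still be introduced (lithiation, borylation and oxidation, or an epoxidation that competes with the prenyl alkene). Ring A, which is free as 10, has to be built as the pentasubstituted A3 in several steps and deprotected again. A2 needs the same prenyl chemistry as 5 plus an alkynylation. 5-exo closure to an aurone competes.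
- Comparison: the chosen route has the C3 oxygen in place before the ring forms, takes ring A from a commodity, and needs about half the steps.

Alternative 2: Ring A is cut at C4a–C5, which gives an acyclic polyketide.
- Forward key step: base acts on methyl (E)-9-[4-(methoxymethoxy)-3-(3-methylbut-2-en-1-yl)phenyl]-3,5,7-trioxonon-8-enoate A5 as the folding substrate. The C6 carbanion attacks the C1 ester in a Claisen closure and enolisation gives (E)-2',4',6'-trihydroxy-4-(methoxymethoxy)-3-(3-methylbut-2-en-1-yl)chalcone A4 as the product of the key step.
- For: it follows the biosynthetic logic, makes ring A without protecting groups and uses only mild base.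
- Against: A4 still lacks ring C and the C3 oxygen. Both would come from an oxidative cyclisation of the Algar–Flynn–Oyamada type, in which a chalcone with a free 6'-hydroxyl tends to give aurones and the prenyl alkene and the free phloroglucinol ring meet alkaline peroxide. A5 can fold in other ways without an enzyme: aldol closure of C2 onto C7 and lactonisation to a 4-hydroxy-2-pyranone. Its preparation needs iterated polyanion acylations.
- Comparison: the effort of building ring A buys nothing, because that ring is available as 10. The chosen route spends its key step on ring C and the oxidation level.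

Alternative 3: Ring B is cut at C1'–C6' and C2'–C3'.
- Forward key step: (1E,3Z)-3-(tert-butyldimethylsiloxy)-1-methoxy-7-methylocta-1,3,6-triene A8 adds across the alkyne of 2-ethynyl-3,5,7-tris(methoxymethoxy)-4H-chromen-4-one A7 in a Diels–Alder reaction. The nucleophilic prenyl-bearing diene terminus bonds to the terminal alkyne carbon. Loss of the methoxy group in a 1,4-elimination then aromatises the adduct to 2-[4-(tert-butyldimethylsiloxy)-3-(3-methylbut-2-en-1-yl)phenyl]-3,5,7-tris(methoxymethoxy)-4H-chromen-4-one A6 as the product of the key step.
- For: in A6 the positions of the prenyl group and the oxygen on ring B follow from the cycloaddition. All oxygens including O3 are present and O4' is differentiated. On ring B regiocontrol it is stronger than the chosen route, and it needs no tin or palladium.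
- Against: A7 is itself a fully oxygenated chromone, so the ring C and C3–O problem is moved to an earlier compound and not solved. Its alkyne is only vinylogously activated and the 3-alkoxy group donates into it, so the cycloaddition needs heat. A8 is a hydrolysis-prone, skipped silyl dienol ether whose regiochemistry and geometry must be controlled. Four protecting groups, three of them acetals, must be removed from A6 beside the alkene.
- Comparison: the chosen route settles ring B by one cross-coupling on a purchased iodide and concentrates its risk in a single step.

Key step: step 5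

Remark on the chemistry: iodophenol 1 and stannane 4 are treated as purchased compounds, as both are catalogue items.

## Route

Step 1
Reactants: 1 4'-hydroxy-3'-iodoacetophenone; 2 chloromethyl methyl ether
Product: 3 3'-iodo-4'-(methoxymethoxy)acetophenone
Conditions: MOMCl (1.3 equiv), i-Pr2NEt (1.5 equiv), CH2Cl2, 0 °C to rt
Reagents that add atoms: chloromethyl methyl ether (2), COCCl
Why: O-alkylation of the acidic ortho-iodophenol by the methoxymethyl oxocarbenium ion (acetal protection); the ketone is untouched, and the acetal should be inert to zerovalent palladium, hydride, enolates and peroxide in steps 2 to 4.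

Step 2
Reactants: 3 3'-iodo-4'-(methoxymethoxy)acetophenone; 4 tributyl(3-methylbut-2-en-1-yl)stannane
Product: 5 4'-(methoxymethoxy)-3'-(3-methylbut-2-en-1-yl)acetophenone
Conditions: Pd(PPh3)4 (5 mol %), DMF, 90 °C, Ar
Reagents that add atoms: tributyl(3-methylbut-2-en-1-yl)stannane (4), CCCC[Sn](CCCC)(CCCC)CC=C(C)C
Why: Stille coupling: zerovalent palladium inserts into the C–I bond, the allyl group passes from tin to palladium, and reductive elimination from the aryl(η3-prenyl)palladium intermediate at its unsubstituted CH2 terminus should give the linear prenyl arene. The iodine fixes the position of the chain, and the neutral medium spares the ketone and the acetal.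

Step 3
Reactants: 5 4'-(methoxymethoxy)-3'-(3-methylbut-2-en-1-yl)acetophenone; 6 diethyl carbonate
Product: 7 ethyl 3-[4-(methoxymethoxy)-3-(3-methylbut-2-en-1-yl)phenyl]-3-oxopropanoate
Conditions: NaH (2.5 equiv), (EtO)2CO (3 equiv), THF, reflux; then cold dil. HCl to pH 5
Reagents that add atoms: diethyl carbonate (6), CCOC(=O)OCC
Why: Crossed Claisen condensation of the methyl ketone enolate with a carbonate that cannot enolise, driven to completion by deprotonation of the β-keto ester formed; neither the acetal nor the isolated alkene reacts with hydride or ethoxide.

Step 4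
Reactants: 7 ethyl 3-[4-(methoxymethoxy)-3-(3-methylbut-2-en-1-yl)phenyl]-3-oxopropanoate; 8 dibenzoyl peroxide
Product: 9 ethyl 2-(benzoyloxy)-3-[4-(methoxymethoxy)-3-(3-methylbut-2-en-1-yl)phenyl]-3-oxopropanoate (racemic)
Conditions: NaH (1.05 equiv), THF, 0 °C; then (PhCO2)2 (1.05 equiv), 0 °C to rt; dil. HCl quench
Reagents that add atoms: dibenzoyl peroxide (8), O=C(OOC(=O)c1ccccc1)c1ccccc1
Why: Enolate α-benzoyloxylation: the stabilised sodium enolate attacks the O–O bond at oxygen and expels benzoate. The new stereocentre is formed racemic and is left uncontrolled, since it is enolisable and becomes the sp2 carbon C3 in step 5. A diacyl peroxide, unlike a peracid, should not transfer oxygen to an unactivated trisubstituted alkene at 0 °C, so the prenyl group is expected to survive.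

Step 5
Reactants: 9 ethyl 2-(benzoyloxy)-3-[4-(methoxymethoxy)-3-(3-methylbut-2-en-1-yl)phenyl]-3-oxopropanoate; 10 phloroglucinol
Product: 12 3-O-benzoyl-4'-O-methoxymethyl isolicoflavonol [5,7-dihydroxy-2-[4-(methoxymethoxy)-3-(3-methylbut-2-en-1-yl)phenyl]-4-oxo-4H-chromen-3-yl benzoate], via acylphloroglucinol diketone 11 (not isolated)
Conditions: neat melt, 10 (1.5 equiv), 230–240 °C, Ar sweep, ca. 1 h (or solvent-free microwave heating to the same temperature)
Reagents that add atoms: none
Why: On heating, 9 should lose ethanol, by transesterification with a hydroxyl of 10 or through the corresponding acylketene, and the acyl group is taken up by a ring carbon of the very electron-rich 10 (directly or by O-to-C migration of the aryl ester), which forms C4–C4a and gives 11. A hydroxyl flanking the new ketone then adds to the aryl ketone carbonyl in a 6-exo-trig closure and the hemiketal loses water, which forms O1–C2 and the aromatic pyranone ring C of 12. The closest known reaction type is the uncatalysed Mentzer condensation of phloroglucinol with ethyl aroylacetates to 5,7-dihydroxyflavones, together with its extension to α-oxygenated aroylacetates, which gives 3-O-substituted flavonols. No stereocentre is created, because the racemic centre of 9 becomes the sp2 carbon C3. The selectivity needed is chromone against 4-arylcoumarin (the Pechmann mode, ring carbon to ketone and hydroxyl to ester); it rests on the absence of acid, on an aryl ketone that is deactivated by its para alkoxy group and crowded by the α-benzoyloxy group, and on the ester being the site that heat activates. Regiochemistry on ring A does not arise because all three carbons and all three hydroxyls of 10 are equivalent, and a second condensation is held back by the acyl group that deactivates ring A of 12 and by the excess of 10. The benzoate keeps O3 non-nucleophilic so that only a ring hydroxyl can close, and any benzoyl group that moves to O5 or O7 is removed in step 6 in any case. The acetal and the prenyl chain meet only heat and weakly acidic phenols, not a Lewis or mineral acid, which is why the phenol of ring B stays masked here.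

Step 6
Reactants: 12 3-O-benzoyl-4'-O-methoxymethyl isolicoflavonol
Product: 14 isolicoflavonol [3,5,7-trihydroxy-2-[4-hydroxy-3-(3-methylbut-2-en-1-yl)phenyl]-4H-chromen-4-one], via 4'-O-methoxymethyl isolicoflavonol 13 (not isolated)
Conditions: K2CO3 (3 equiv), degassed MeOH, rt, Ar; then aq. HCl (3 M, to ca. 0.5 M free acid), 40–45 °C
Reagents that add atoms: none
Why: Base-mediated transesterification (methanolysis) of the activated enol benzoate should give 13. After acidification the methoxymethyl acetal is exchanged by acid-catalysed transacetalisation through its oxocarbenium ion, which is far faster than protonation of the trisubstituted alkene in dilute methanolic acid at 40 °C. Air is excluded while the flavonol is ionised, because its anion is oxidised readily.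

## Compound list

1 | 4'-hydroxy-3'-iodoacetophenone | CC(=O)c1ccc(O)c(I)c1 | starting material
2 | chloromethyl methyl ether | COCCl | starting material
3 | 3'-iodo-4'-(methoxymethoxy)acetophenone | CC(=O)c1ccc(OCOC)c(I)c1 | intermediate
4 | tributyl(3-methylbut-2-en-1-yl)stannane | CCCC[Sn](CCCC)(CCCC)CC=C(C)C | starting material
5 | 4'-(methoxymethoxy)-3'-(3-methylbut-2-en-1-yl)acetophenone | CC(=O)c1ccc(OCOC)c(CC=C(C)C)c1 | intermediate
6 | diethyl carbonate | CCOC(=O)OCC | starting material
7 | ethyl 3-[4-(methoxymethoxy)-3-(3-methylbut-2-en-1-yl)phenyl]-3-oxopropanoate | CCOC(=O)CC(=O)c1ccc(OCOC)c(CC=C(C)C)c1 | intermediate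
8 | dibenzoyl peroxide | O=C(OOC(=O)c1ccccc1)c1ccccc1 | starting material
9 | ethyl 2-(benzoyloxy)-3-[4-(methoxymethoxy)-3-(3-methylbut-2-en-1-yl)phenyl]-3-oxopropanoate (racemic) | CCOC(=O)C(OC(=O)c1ccccc1)C(=O)c1ccc(OCOC)c(CC=C(C)C)c1 | intermediate
10 | phloroglucinol (benzene-1,3,5-triol) | Oc1cc(O)cc(O)c1 | starting material
11 | 1-[4-(methoxymethoxy)-3-(3-methylbut-2-en-1-yl)phenyl]-1,3-dioxo-3-(2,4,6-trihydroxyphenyl)propan-2-yl benzoate (racemic, not isolated) | O=C(c1c(O)cc(O)cc1O)C(OC(=O)c1ccccc1)C(=O)c1ccc(OCOC)c(CC=C(C)C)c1 | intermediate
12 | 5,7-dihydroxy-2-[4-(methoxymethoxy)-3-(3-methylbut-2-en-1-yl)phenyl]-4-oxo-4H-chromen-3-yl benzoate | CC(C)=CCc1cc(-c2oc3cc(O)cc(O)c3c(=O)c2OC(=O)c2ccccc2)ccc1OCOC | intermediate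
13 | 3,5,7-trihydroxy-2-[4-(methoxymethoxy)-3-(3-methylbut-2-en-1-yl)phenyl]-4H-chromen-4-one (not isolated) | CC(C)=CCc1cc(-c2oc3cc(O)cc(O)c3c(=O)c2O)ccc1OCOC | intermediate
14 | isolicoflavonol, 3,5,7-trihydroxy-2-[4-hydroxy-3-(3-methylbut-2-en-1-yl)phenyl]-4H-chromen-4-one | CC(C)=CCc1cc(-c2oc3cc(O)cc(O)c3c(=O)c2O)ccc1O | target

## Step count and the least certain steps

Total: 6 steps. Longest linear sequence: 6 steps, from 1 to 14; compounds 2, 4, 6, 8 and 10 are purchased.

**Step 5 (key step).** What may go wrong is thermal breakdown of 9 before productive acyl transfer. The benzoyl group can shift across the enediol of the enolised keto ester or pass to a hydroxyl of 10, and the benzoic acid set free could then steer part of the material into the coumarin mode and strip the acetal. Loss of the acetal is not fatal in itself, but a free 4'-hydroxyl at this temperature could add to the prenyl alkene. The fallback takes the C3 oxygen out of the thermal step and installs it afterwards. It sets out from 7, which is condensed with 10 under the conditions of step 5, the classical case without an α-substituent, to give 5,7-dihydroxy-2-[4-(methoxymethoxy)-3-(3-methylbut-2-en-1-yl)phenyl]-4H-chromen-4-one F1 as a flavone with hydrogen at C3. NaH and 2 in DMF then convert F1 into 5,7-bis(methoxymethoxy)-2-[4-(methoxymethoxy)-3-(3-methylbut-2-en-1-yl)phenyl]-4H-chromen-4-one A1 which is the compound that alternative 1 would deliver. LiN(i-Pr)2 in THF at −78 °C metallates C3 of A1 and B(OMe)3 traps the anion. H2O2 with aqueous NaOH then oxidises the boronate to 3-hydroxy-5,7-bis(methoxymethoxy)-2-[4-(methoxymethoxy)-3-(3-methylbut-2-en-1-yl)phenyl]-4H-chromen-4-one F2 and leaves the alkene alone, because this oxidant is nucleophilic. Dilute methanolic HCl removes the three acetals of F2 and the sequence returns to the route at 14.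

**Step 4.** What may go wrong is attack of the ambident enolate on a carbonyl of 8 instead of the O–O bond (C- or O-benzoylation), a second oxygenation, or radical decomposition of the peroxide that engages the allylic positions of the prenyl chain. The fallback sets out from 7 and uses no oxidant. Regitz diazo transfer (4-acetamidobenzenesulfonyl azide, Et3N, MeCN) gives ethyl 2-diazo-3-[4-(methoxymethoxy)-3-(3-methylbut-2-en-1-yl)phenyl]-3-oxopropanoate F3 from 7. Rh2(OAc)4 with excess benzoic acid in CH2Cl2 then converts F3 by carbenoid insertion into the O–H bond of the acid, and the sequence returns to the route at 9.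

**Step 2.** What may go wrong is loss of regiocontrol in the allyl transfer (bond formation at the tertiary terminus), or migration of the double bond into conjugation with the ring through a palladium hydride. Either gives isomers that are hard to separate. The fallback sets out from 3 and removes the regiochemical question. Stille coupling with allyltributylstannane, which is symmetric with respect to this problem, gives 3'-allyl-4'-(methoxymethoxy)acetophenone F4 from 3. Cross-metathesis of F4 with 2-methylbut-2-ene and the second-generation Grubbs catalyst RuCl2(=CHPh)(PCy3)(H2IMes) then builds the trisubstituted alkene and returns to the route at 5.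

**Step 6.** What may go wrong during the acid stage is protonation of the alkene and its capture by the freed 4'-hydroxyl (chroman formation) or by methanol. During the basic stage the flavonol anion may be oxidised by air. The fallback changes the protecting group so that no acid is needed at the end. It sets out from 1, which with 2-(trimethylsilyl)ethoxymethyl chloride and i-Pr2NEt in CH2Cl2 gives 3'-iodo-4'-{[2-(trimethylsilyl)ethoxy]methoxy}acetophenone F5 in place of 3. The chemistry of steps 2 to 5 is then repeated on this series. Coupling of F5 with 4 gives 4'-{[2-(trimethylsilyl)ethoxy]methoxy}-3'-(3-methylbut-2-en-1-yl)acetophenone F6 as the prenyl ketone. Condensation of F6 with 6 gives ethyl 3-[3-(3-methylbut-2-en-1-yl)-4-{[2-(trimethylsilyl)ethoxy]methoxy}phenyl]-3-oxopropanoate F7 as the β-keto ester. The enolate of F7 reacts with 8 to give racemic ethyl 2-(benzoyloxy)-3-[3-(3-methylbut-2-en-1-yl)-4-{[2-(trimethylsilyl)ethoxy]methoxy}phenyl]-3-oxopropanoate F8 as the condensation partner. The melt of F8 with 10 gives 5,7-dihydroxy-2-[3-(3-methylbut-2-en-1-yl)-4-{[2-(trimethylsilyl)ethoxy]methoxy}phenyl]-4-oxo-4H-chromen-3-yl benzoate F9 as the protected flavonol. K2CO3 in degassed methanol converts F9 into 3,5,7-trihydroxy-2-[3-(3-methylbut-2-en-1-yl)-4-{[2-(trimethylsilyl)ethoxy]methoxy}phenyl]-4H-chromen-4-one F10 under argon. Bu4NF in THF with DMPU at 60 °C under argon then fragments the silylethyl acetal of F10 and the sequence returns to the route at 14.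

## Further compounds

F1 | step 5 | 5,7-dihydroxy-2-[4-(methoxymethoxy)-3-(3-methylbut-2-en-1-yl)phenyl]-4H-chromen-4-one | CC(C)=CCc1cc(-c2cc(=O)c3c(O)cc(O)cc3o2)ccc1OCOC
F2 | step 5 | 3-hydroxy-5,7-bis(methoxymethoxy)-2-[4-(methoxymethoxy)-3-(3-methylbut-2-en-1-yl)phenyl]-4H-chromen-4-one | CC(C)=CCc1cc(-c2oc3cc(OCOC)cc(OCOC)c3c(=O)c2O)ccc1OCOC
F3 | step 4 | ethyl 2-diazo-3-[4-(methoxymethoxy)-3-(3-methylbut-2-en-1-yl)phenyl]-3-oxopropanoate | CCOC(=O)C(=[N+]=[N-])C(=O)c1ccc(OCOC)c(CC=C(C)C)c1
F4 | step 2 | 3'-allyl-4'-(methoxymethoxy)acetophenone | CC(=O)c1ccc(OCOC)c(CC=C)c1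
F5 | step 6 | 3'-iodo-4'-{[2-(trimethylsilyl)ethoxy]methoxy}acetophenone | CC(=O)c1ccc(OCOCC[Si](C)(C)C)c(I)c1
F6 | step 6 | 4'-{[2-(trimethylsilyl)ethoxy]methoxy}-3'-(3-methylbut-2-en-1-yl)acetophenone | CC(=O)c1ccc(OCOCC[Si](C)(C)C)c(CC=C(C)C)c1
F7 | step 6 | ethyl 3-[3-(3-methylbut-2-en-1-yl)-4-{[2-(trimethylsilyl)ethoxy]methoxy}phenyl]-3-oxopropanoate | CCOC(=O)CC(=O)c1ccc(OCOCC[Si](C)(C)C)c(CC=C(C)C)c1
F8 | step 6 | racemic ethyl 2-(benzoyloxy)-3-[3-(3-methylbut-2-en-1-yl)-4-{[2-(trimethylsilyl)ethoxy]methoxy}phenyl]-3-oxopropanoate | CCOC(=O)C(OC(=O)c1ccccc1)C(=O)c1ccc(OCOCC[Si](C)(C)C)c(CC=C(C)C)c1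
F9 | step 6 | 5,7-dihydroxy-2-[3-(3-methylbut-2-en-1-yl)-4-{[2-(trimethylsilyl)ethoxy]methoxy}phenyl]-4-oxo-4H-chromen-3-yl benzoate | CC(C)=CCc1cc(-c2oc3cc(O)cc(O)c3c(=O)c2OC(=O)c2ccccc2)ccc1OCOCC[Si](C)(C)C
F10 | step 6 | 3,5,7-trihydroxy-2-[3-(3-methylbut-2-en-1-yl)-4-{[2-(trimethylsilyl)ethoxy]methoxy}phenyl]-4H-chromen-4-one | CC(C)=CCc1cc(-c2oc3cc(O)cc(O)c3c(=O)c2O)ccc1OCOCC[Si](C)(C)C
A1 | alternative 1 | 5,7-bis(methoxymethoxy)-2-[4-(methoxymethoxy)-3-(3-methylbut-2-en-1-yl)phenyl]-4H-chromen-4-one | CC(C)=CCc1cc(-c2cc(=O)c3c(OCOC)cc(OCOC)cc3o2)ccc1OCOC
A2 | alternative 1 | 3-[4-(methoxymethoxy)-3-(3-methylbut-2-en-1-yl)phenyl]prop-2-ynoic acid | OC(=O)C#Cc1ccc(OCOC)c(CC=C(C)C)c1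
A3 | alternative 1 | 3,5-bis(methoxymethoxy)-2-(trimethylsilyl)phenyl trifluoromethanesulfonate | COCOc1cc(OCOC)c([Si](C)(C)C)c(OS(=O)(=O)C(F)(F)F)c1
A4 | alternative 2 | (E)-2',4',6'-trihydroxy-4-(methoxymethoxy)-3-(3-methylbut-2-en-1-yl)chalcone | O=C(/C=C/c1ccc(OCOC)c(CC=C(C)C)c1)c1c(O)cc(O)cc1O
A5 | alternative 2 | methyl (E)-9-[4-(methoxymethoxy)-3-(3-methylbut-2-en-1-yl)phenyl]-3,5,7-trioxonon-8-enoate | COC(=O)CC(=O)CC(=O)CC(=O)/C=C/c1ccc(OCOC)c(CC=C(C)C)c1
A6 | alternative 3 | 2-[4-(tert-butyldimethylsiloxy)-3-(3-methylbut-2-en-1-yl)phenyl]-3,5,7-tris(methoxymethoxy)-4H-chromen-4-one | CC(C)=CCc1cc(-c2oc3cc(OCOC)cc(OCOC)c3c(=O)c2OCOC)ccc1O[Si](C)(C)C(C)(C)C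
A7 | alternative 3 | 2-ethynyl-3,5,7-tris(methoxymethoxy)-4H-chromen-4-one | C#Cc1oc2cc(OCOC)cc(OCOC)c2c(=O)c1OCOC
A8 | alternative 3 | (1E,3Z)-3-(tert-butyldimethylsiloxy)-1-methoxy-7-methylocta-1,3,6-triene | CO/C=C/C(O[Si](C)(C)C(C)(C)C)=C/CC=C(C)C
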